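The spiro carbon C8 is treated as a former ketone carbon, not as the end of caryophyllene's exocyclic alkene. In the key step the C8=O of kobusone supplies C8 and the pyran oxygen: the ester enolate of a syncarpic fragment, whose isobutyl-bearing C1′ is already set by NHC catalysis, forms C13–C8, and the tertiary alkoxide then closes the dihydropyran by displacing methoxide at C3′ of the trione enol ether. One operation joins both halves, builds the spiro ring and fixes C8 by delivering carbon, not oxygen, to the open face. The precursors are a nor-ketone epoxide, which later unfolds into the Z-C3=C4/C5–OH unit, and a benzyl ester that acts as traceless activator.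

Key step: step 4

Remark: caryophyllane locants are used (C12 = methyl on C4, C13 = former exocyclic carbon = pyran CH2, C1′ = isobutyl-bearing carbon, C2′=C3′ = enol-ether carbons of the trione with C3′ bearing the ring oxygen); 3 and 4 are taken as catalogue compounds, and the catalyst sense in step 2 and the carbonyl face attacked in step 4 are assigned from models and analogy, not from experiment.

Step 1
Reactants: 1 (−)-caryophyllene oxide
Product: 2 kobusone [(1R,4R,5R,9S)-4,5-epoxy-13-norcaryophyllan-8-one]
Conditions: O3, CH2Cl2, −78 °C; then Me2S, −78 → 23 °C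
Reagents that add atoms: ozone, [O-][O+]=O
Why: Ozonolysis with reductive work-up cleaves the exocyclic C8=C13 bond, the only alkene of 1, to the C8 ketone while the epoxide and all stereocenters are untouched.

Step 2
Reactants: 3 syncarpic acid; 4 (E)-5-methylhex-2-enal
Product: 5 (4S)-4-isobutyl-6,6,8,8-tetramethyl-3,4-dihydro-2H-chromene-2,5,7(6H,8H)-trione (enol lactone)
Conditions: aminoindanol-derived N-mesityl triazolium chloride (10 mol %, the enantiomer that gives the 4S lactone), DBU (cat.), 3,3′,5,5′-tetra-tert-butyldiphenoquinone (1.1 equiv), THF, 23 °C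
Reagents that add atoms: none
Why: Oxidative NHC [3+3] annulation: the Breslow intermediate of 4 is oxidised to the α,β-unsaturated acyl azolium, the enol carbon of 3 adds to its β-carbon and the enol oxygen is acylated with release of the carbene, the chiral triazolium shielding one face of the acyl azolium and thereby setting C1′.

Step 3
Reactants: 5 enol lactone
Product: 7 benzyl (3S)-3-(2-methoxy-3,3,5,5-tetramethyl-4,6-dioxocyclohex-1-en-1-yl)-5-methylhexanoate, via enol benzyl ester 6 (not isolated)
Conditions: BnOH, DMAP (cat.), CH2Cl2, 23 °C; then TMSCHN2, MeOH–toluene, 0 °C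
Reagents that add atoms: benzyl alcohol, OCc1ccccc1; trimethylsilyldiazomethane, C[Si](C)(C)C=[N+]=[N-]
Why: The enol lactone is a vinylogous anhydride and is opened by benzyl alcohol through DMAP acyl transfer, and the liberated acidic enol is O-methylated by TMSCHN2, which blocks relactonisation and gives a single enol ether because the two enol oxygens are equivalent by symmetry; C1′ is not touched.

Step 4
Reactants: 7 benzyl ester fragment; 2 kobusone
Product: 9 13-benzyloxycarbonyl-4,5-epoxy spiro-dihydropyran adduct (1R,4R,5R,9S,1′S; C8 as in the target; both C13 epimers), via lithium aldolate 8 (not isolated)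
Conditions: LiHMDS (1.05 equiv), THF, −78 °C; add 2, −78 → 0 °C; aq NH4Cl
Reagents that add atoms: none
Why: LiHMDS forms the ester enolate at C13, the only acidic C–H of 7 because the trione ring has no α-hydrogen, and this enolate adds to the C8 carbonyl of 2 (ester-enolate aldol, Reformatsky-type C–C bond formation). The tertiary lithium alkoxide 8 then attacks C3′ of the 3-methoxy-enone and expels methoxide (intramolecular vinylogous transesterification by addition–elimination), which draws the aldolate out of the retro-aldol equilibrium. The dihydropyran closes by a six-membered attack on the trigonal C3′ that lies inside the new ring (6-endo-trig, then loss of methoxide). C8 is set in the aldol step by substrate control: in the conformer with C=O eclipsing the cyclobutane C9–C10 bond the enolate should take the carbonyl face turned away from C1 and the ring interior, which puts C13 anti to C1 and the oxygen on the ring side, the 8S array of the target and the opposite of oxygen delivery to that same open face of an exocyclic alkene. C1′ comes unchanged from 7, and C13 forms as an epimer mixture that step 6 erases. The step needs C-attack on the ketone to outrun proton transfer from C7/C9, which low temperature, the lithium counter-ion and the fully consumed hindered base should secure, while the epoxide is inert to enolates without a Lewis acid.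

Step 5
Reactants: 9 benzyl ester adduct
Product: 10 13-carboxy-4,5-epoxy spiro-dihydropyran adduct (both C13 epimers)
Conditions: H2 (1 atm), 10% Pd/C, EtOAc, 23 °C
Reagents that add atoms: none
Why: Hydrogenolysis of the benzyl ester under neutral conditions should leave the trisubstituted alkyl epoxide and the tetrasubstituted push–pull enol ether (the only C=C present) untouched and avoids any base that could open the pyran by β-elimination.

Step 6
Reactants: 10 carboxylic acid
Product: 12 (1R,4R,5R,8S,9S,1′S)-4,5-epoxy spiro-dihydropyran adduct (epoxide isomer of the target), via Barton ester 11 (not isolated)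
Conditions: 1-hydroxypyridine-2(1H)-thione, DCC, DMAP (cat.), CH2Cl2, 0 → 23 °C, dark; then t-BuSH, hν (tungsten lamp), 23 °C
Reagents that add atoms: none
Why: Barton reductive decarboxylation: the thiohydroxamate ester fragments under light to CO2 and the secondary C13 radical, which takes hydrogen from the thiol faster than any fragmentation of the β C–O bond, so the activating carboxyl leaves tracelessly and the C13 stereocenter disappears.

Step 7
Reactants: 12 epoxide adduct
Product: 13 5-epi-tomentodione P [(3Z,5R)-allylic alcohol]
Conditions: Et2Al–TMP (from Et2AlCl and LiTMP, itself from TMP and n-BuLi), toluene, 0 °C; Rochelle salt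
Reagents that add atoms: none
Why: Aluminium amide epoxide-to-allylic-alcohol isomerisation: aluminium binds the epoxide oxygen and the hindered amide removes, through a cyclic syn transition state, the C3 hydrogen that lies cis to H5 (not a C12 hydrogen), so that C4–O breaks, C5–O keeps its configuration and the unstrained cis (Z) C3=C4 bond of the nine-membered ring should form.

Step 8
Reactants: 13 allylic alcohol
Product: 14 5-dehydrotomentodione P [(3Z)-en-5-one]
Conditions: Dess–Martin periodinane, NaHCO3, CH2Cl2, 0 → 23 °C
Reagents that add atoms: none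
Why: Dess–Martin oxidation of the secondary allylic alcohol gives the Z-enone under buffered neutral conditions and removes the C5 configuration inherited from the epoxide, which is the wrong one for the target.

Step 9
Reactants: 14 enone
Product: 15 tomentodione P
Conditions: (R)-Me-CBS (20 mol %), catecholborane, toluene, −78 °C; then MeOH, aq NaOH
Reagents that add atoms: none
Why: Corey–Bakshi–Shibata reduction: the (R)-oxazaborolidine binds the C5 carbonyl with the α-methyl alkenyl side (C4) as large and C6H2 as small group and delivers hydride 1,2 to give the 5S carbinol, while catecholborane at −78 °C should leave the vinylogous ester, the ketone between the two CMe2 groups and the alkene alone.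

Compound list
1 | (−)-caryophyllene oxide, (1R,4R,5R,9S)-4,5-epoxycaryophyll-8(13)-ene | C[C@@]12CC[C@@H]3[C@H](CC3(C)C)C(=C)CC[C@H]1O2 | starting material
2 | kobusone, (1R,4R,5R,9S)-4,5-epoxy-13-norcaryophyllan-8-one | C[C@@]12CC[C@@H]3[C@H](CC3(C)C)C(=O)CC[C@H]1O2 | intermediate
3 | syncarpic acid, 2,2,4,4-tetramethylcyclohexane-1,3,5-trione | CC1(C)C(=O)CC(=O)C(C)(C)C1=O | starting material
4 | (E)-5-methylhex-2-enal | CC(C)C/C=C/C=O | starting material
5 | (4S)-4-isobutyl-6,6,8,8-tetramethyl-3,4-dihydro-2H-chromene-2,5,7(6H,8H)-trione | O=C1C[C@H](CC(C)C)C2=C(O1)C(C)(C)C(=O)C(C)(C)C2=O | intermediate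
6 | benzyl (3S)-3-(2-hydroxy-3,3,5,5-tetramethyl-4,6-dioxocyclohex-1-en-1-yl)-5-methylhexanoate | O=C(OCc1ccccc1)C[C@H](CC(C)C)C1=C(O)C(C)(C)C(=O)C(C)(C)C1=O | intermediate
7 | benzyl (3S)-3-(2-methoxy-3,3,5,5-tetramethyl-4,6-dioxocyclohex-1-en-1-yl)-5-methylhexanoate | O=C(OCc1ccccc1)C[C@H](CC(C)C)C1=C(OC)C(C)(C)C(=O)C(C)(C)C1=O | intermediate
8 | lithium aldolate of 7 and 2 (C8 alkoxide, both C13 epimers) | C[C@@]12CC[C@@H]3[C@H](CC3(C)C)[C@]([O-])(CC[C@H]1O2)C(C(=O)OCc1ccccc1)[C@H](CC(C)C)C1=C(OC)C(C)(C)C(=O)C(C)(C)C1=O.[Li+] | intermediate
9 | 13-benzyloxycarbonyl-4,5-epoxy spiro-dihydropyran adduct (both C13 epimers) | C[C@@]12CC[C@@H]3[C@H](CC3(C)C)[C@]4(CC[C@H]1O2)C(C(=O)OCc1ccccc1)[C@H](CC(C)C)C1=C(O4)C(C)(C)C(=O)C(C)(C)C1=O | intermediate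
10 | 13-carboxy-4,5-epoxy spiro-dihydropyran adduct (both C13 epimers) | C[C@@]12CC[C@@H]3[C@H](CC3(C)C)[C@]4(CC[C@H]1O2)C(C(=O)O)[C@H](CC(C)C)C1=C(O4)C(C)(C)C(=O)C(C)(C)C1=O | intermediate
11 | Barton ester of 10 (2-thioxopyridin-1(2H)-yl ester) | C[C@@]12CC[C@@H]3[C@H](CC3(C)C)[C@]4(CC[C@H]1O2)C(C(=O)ON5C=CC=CC5=S)[C@H](CC(C)C)C1=C(O4)C(C)(C)C(=O)C(C)(C)C1=O | intermediate
12 | (1R,4R,5R,8S,9S,1′S)-4,5-epoxy spiro-dihydropyran adduct | C[C@@]12CC[C@@H]3[C@H](CC3(C)C)[C@]4(CC[C@H]1O2)C[C@H](CC(C)C)C1=C(O4)C(C)(C)C(=O)C(C)(C)C1=O | intermediate
13 | 5-epi-tomentodione P, (1R,3Z,5R,8S,9S,1′S) | C/C1=C/C[C@@H]2[C@H](CC2(C)C)[C@]2(CC[C@H]1O)C[C@H](CC(C)C)C1=C(O2)C(C)(C)C(=O)C(C)(C)C1=O | intermediate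
14 | 5-dehydrotomentodione P, (1R,3Z,8S,9S,1′S)-3-en-5-one | C/C1=C/C[C@@H]2[C@H](CC2(C)C)[C@]2(CCC1=O)C[C@H](CC(C)C)C1=C(O2)C(C)(C)C(=O)C(C)(C)C1=O | intermediate
15 | tomentodione P, (1R,3Z,5S,8S,9S,1′S) | C/C1=C/C[C@@H]2[C@H](CC2(C)C)[C@]2(CC[C@@H]1O)C[C@H](CC(C)C)C1=C(O2)C(C)(C)C(=O)C(C)(C)C1=O | target

Total step count: 9
Longest linear sequence: 8 steps (steps 2 to 9, from 3 and 4); the terpene branch (step 1) joins at step 4.

Steps most likely to fail

Step 4. The enolate may deprotonate 2 at C7/C9 instead of adding to the hindered carbonyl. The aldolate may revert on warming before the tertiary alkoxide reaches the congested C3′. The enolate may also take the other carbonyl face and give the C8 epimer. The fallback leaves the ketone logic and forms the pyran from the alkene instead. It sets out from 1 and 3: condensation of 3 with 3-methylbutanal (ethylenediammonium diacetate, toluene, 80 °C) generates the alkylidene trione F1 in the presence of 1. Inverse-demand hetero-Diels–Alder addition of F1 to the exocyclic alkene of 1, its only alkene, forms the same ring with oxygen on C8. After separation from stereoisomers at C8 and C1′ the route is rejoined at 12.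

Step 7. The amide may remove a C12 methyl hydrogen and give the exocyclic alkene, or the ring may deliver the E alkene. The fallback accepts the exocyclic regiochemistry and corrects it at the enone stage. It sets out from 12: Al(OiPr)3 in refluxing toluene gives the exocyclic allylic alcohol F2. Dess–Martin oxidation gives the exocyclic enone F3. RhCl3·3H2O in ethanol at 70 °C moves the double bond into conjugation inside the ring, and the route is rejoined at 14.

Step 9. The bias of the nine-membered ring may oppose the catalyst and lower facial selectivity, or conjugate reduction may compete. The fallback sets C5 by substitution instead of reduction. It sets out from 13 and skips 14: Mitsunobu reaction with 4-nitrobenzoic acid, PPh3 and DIAD in THF inverts C5 and gives the (5S)-4-nitrobenzoate F4. Brief methanolysis (K2CO3, MeOH, 0 °C) releases the alcohol, and the route is rejoined at 15.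

Further compounds
F1 | step 4 | 2-(3-methylbutylidene)-4,4,6,6-tetramethylcyclohexane-1,3,5-trione | CC(C)CC=C1C(=O)C(C)(C)C(=O)C(C)(C)C1=O
F2 | step 7 | (5R)-4(12)-exocyclic allylic alcohol isomer of 13 | C=C1CC[C@@H]2[C@H](CC2(C)C)[C@]2(CC[C@H]1O)C[C@H](CC(C)C)C1=C(O2)C(C)(C)C(=O)C(C)(C)C1=O
F3 | step 7 | 4(12)-exocyclic enone isomer of 14 | C=C1CC[C@@H]2[C@H](CC2(C)C)[C@]2(CCC1=O)C[C@H](CC(C)C)C1=C(O2)C(C)(C)C(=O)C(C)(C)C1=O
F4 | step 9 | (5S)-4-nitrobenzoate of 15 | C/C1=C/C[C@@H]2[C@H](CC2(C)C)[C@]2(CC[C@@H]1OC(=O)c1ccc(cc1)[N+](=O)[O-])C[C@H](CC(C)C)C1=C(O2)C(C)(C)C(=O)C(C)(C)C1=O
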